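**Retrosynthetic overview**

1. Labdane numbering is used: ring A = C1–C5, C10; ring B = C5–C10; C17 = formyl carbon; C11–C16 = side chain. The enabling feature is in ring B. C8 is a CH carbon flanked by C7 and C9, and it carries C17 axially, cis to the C9 chain and syn to the angular methyl C20. C17 can therefore be read back into the ring as a seventh member between C9 and C8.
2. Ring B comes from the seven-membered ring C5–C6–C7–C8–C17–C9–C10 with a cis alkene at C17=C8. Face-selective epoxidation and a bromide-relayed semipinacol 1,2-shift expel C17 as the aldehyde.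
3. C9 and the position of that alkene come from formate hydrogenolysis of a tertiary allylic carbonate made from the C9 enone. The Z-enoate comes from syn carbocupration of an alkynoate.
4. Ring A is annulated onto 2-methylcycloheptane-1,3-dione with ethyl vinyl ketone. An amino-acid aldol sets C10, reductive methylation sets C5 and the gem-dimethyl group, and borohydride sets C3.
5. Order of rings: the seven-membered ring is bought, ring A is annulated onto it, and ring B is formed by contraction in the last step.

Key step: step 14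

Assumption: the route is written for the phenylalanine enantiomer that gives the (4aR)-enedione 5 in step 3.

**Step 1**
Reactants: 1 cycloheptane-1,3-dione
Product: 2 2-methylcycloheptane-1,3-dione
Conditions: MeI, K2CO3, acetone, reflux
Reagents that add atoms: iodomethane, CI
Why: Malonate-type C-alkylation of the stabilised 1,3-diketone enolate with the smallest soft electrophile should stop at the monomethyl compound when base and MeI are limited to one equivalent.

**Step 2**
Reactants: 2 2-methylcycloheptane-1,3-dione; 3 pent-1-en-3-one (ethyl vinyl ketone)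
Product: 4 2-methyl-2-(3-oxopentyl)cycloheptane-1,3-dione
Conditions: Et3N (cat.), MeCN, 40 °C
Reagents that add atoms: none
Why: Amine-catalysed Michael addition of the acidic 2-methyl-1,3-dione to an unhindered vinyl ketone builds the future quaternary carbon C10 in prochiral form, so no stereocentre is set yet.

**Step 3**
Reactants: 4 2-methyl-2-(3-oxopentyl)cycloheptane-1,3-dione
Product: 5 (4aR)-1,4a-dimethyl-4,4a,6,7,8,9-hexahydro-3H-benzo[7]annulene-2,5-dione
Conditions: phenylalanine (the antipode that furnishes the (4aR) product), (+)-camphor-10-sulfonic acid, DMF, 30 to 70 °C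
Reagents that add atoms: none
Why: In this Hajos–Parrish–Eder–Sauer–Wiechert reaction the amino-acid enamine of the side-chain ketone differentiates the two enantiotopic ring carbonyls in the intramolecular aldol step, which fixes C10 as R and closes ring A, and dehydration gives the conjugated enone.

**Step 4**
Reactants: 5 (4aR)-1,4a-dimethyl-4,4a,6,7,8,9-hexahydro-3H-benzo[7]annulene-2,5-dione
Product: 6 (4aR)-1,4a-dimethyl-4,4a,6,7,8,9-hexahydro-3H-spiro[benzo[7]annulene-5,2'-[1,3]dioxolan]-2-one
Conditions: TMSOCH2CH2OTMS, TMSOTf (cat.), CH2Cl2, −78 to −20 °C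
Reagents that add atoms: 1,2-bis(trimethylsilyloxy)ethane, C[Si](C)(C)OCCO[Si](C)(C)C
Why: Noyori ketalisation under kinetic control converts the saturated C9 ketone and leaves the less electrophilic conjugated C3 enone untouched, which masks C9 for the dissolving-metal step.

**Step 5**
Reactants: 6 (4aR)-1,4a-dimethyl-4,4a,6,7,8,9-hexahydro-3H-spiro[benzo[7]annulene-5,2'-[1,3]dioxolan]-2-one
Product: 8 trans-fused (4aR,9aR)-1,1,4a-trimethylperhydrospiro[benzo[7]annulene-5,2'-[1,3]dioxolan]-2-one, via lithium enolate 7 (not isolated)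
Conditions: Li, NH3(l)–THF, H2O (1 equiv), −78 to −33 °C; isoprene; MeI
Reagents that add atoms: iodomethane, CI
Why: In this Stork reductive alkylation, electron transfer to the enone and axial protonation at C5 give the trans ring fusion (H5 opposite to C20), and the regiodefined lithium enolate 7 is methylated at C4 to complete the gem-dimethyl group.

**Step 6**
Reactants: 8 trans-fused (4aR,9aR)-1,1,4a-trimethylperhydrospiro[benzo[7]annulene-5,2'-[1,3]dioxolan]-2-one
Product: 10 (2R,4aR,9aR)-2-hydroxy-1,1,4a-trimethylperhydrobenzo[7]annulen-5-one, via hydroxy ketal 9 (not isolated)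
Conditions: NaBH4, MeOH, 0 °C; then 2 M HCl, THF, rt
Reagents that add atoms: water, O
Why: Borohydride attacks the C3 ketone along the axial line from the face opposite to the axial methyl groups on C4 and C10 and so gives the equatorial (3R) alcohol, after which acetal hydrolysis in aqueous acid returns the C9 ketone.

**Step 7**
Reactants: 10 (2R,4aR,9aR)-2-hydroxy-1,1,4a-trimethylperhydrobenzo[7]annulen-5-one
Product: 11 (2R,4aR,9aR)-2-(tert-butyldimethylsilyloxy)-1,1,4a-trimethylperhydrobenzo[7]annulen-5-one
Conditions: TBSOTf, 2,6-lutidine, CH2Cl2, −78 to 0 °C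
Reagents that add atoms: tert-butyldimethylsilyl triflate, CC(C)(C)[Si](C)(C)OS(=O)(=O)C(F)(F)F
Why: Silylation with the reactive triflate overcomes the neopentyl hindrance at C3 and gives an ether that survives the organometallic, palladium and cuprate steps.

**Step 8**
Reactants: 11 (2R,4aR,9aR)-2-(tert-butyldimethylsilyloxy)-1,1,4a-trimethylperhydrobenzo[7]annulen-5-one
Product: 12 (2R,4aR,9aR)-2-(tert-butyldimethylsilyloxy)-1,1,4a-trimethyl-1,2,3,4,4a,8,9,9a-octahydro-5H-benzo[7]annulen-5-one
Conditions: IBX (1.3 equiv), DMSO–PhF, 70 °C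
Reagents that add atoms: none
Why: IBX dehydrogenation proceeds through the only possible enol, toward C17, because C10 is quaternary, and so places the alkene between C17 and C8.

**Step 9**
Reactants: 12 (2R,4aR,9aR)-2-(tert-butyldimethylsilyloxy)-1,1,4a-trimethyl-1,2,3,4,4a,8,9,9a-octahydro-5H-benzo[7]annulen-5-one; 13 (4-bromobut-1-yn-1-yl)trimethylsilane
Product: 15 (2R,4aR,5R,9aR)-2-(tert-butyldimethylsilyloxy)-1,1,4a-trimethyl-5-[4-(trimethylsilyl)but-3-yn-1-yl]-2,3,4,4a,5,8,9,9a-octahydro-1H-benzo[7]annulen-5-yl methyl carbonate, via bromomagnesium alkoxide 14 (not isolated)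
Conditions: 13, Mg, THF; LaCl3·2LiCl, 12, THF, −40 to 0 °C; then ClCO2Me, 0 °C to rt
Reagents that add atoms: methyl chloroformate, COC(=O)Cl
Why: Lanthanum-assisted 1,2-addition of the Grignard reagent made from 13 should take place at C9 from the face opposite to C20, which puts the oxygen on the methyl face, and the alkoxide 14 is acylated in the same flask to the allylic carbonate.

**Step 10**
Reactants: 15 (the tertiary allylic methyl carbonate)
Product: 16 tert-butyldimethyl{[(2R,4aS,5R,9aS)-1,1,4a-trimethyl-5-[4-(trimethylsilyl)but-3-yn-1-yl]-2,3,4,4a,5,8,9,9a-octahydro-1H-benzo[7]annulen-2-yl]oxy}silane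
Conditions: Pd(OAc)2 (5 mol %), PBu3 (10 mol %), HCO2H, Et3N, THF, 40 °C
Reagents that add atoms: none
Why: In this Tsuji hydrogenolysis, zerovalent palladium ionises the carbonate from the face opposite to the leaving group, binds at the less hindered terminus C8 and passes formate hydride to the more substituted terminus C9 on its own face, which sets C9 (H9 opposite to C20, chain on the methyl face) and leaves the cis alkene at C17=C8.

**Step 11**
Reactants: 16 (the silyl alkyne)
Product: 18 methyl 5-[(2R,4aS,5R,9aS)-2-(tert-butyldimethylsilyloxy)-1,1,4a-trimethyl-2,3,4,4a,5,8,9,9a-octahydro-1H-benzo[7]annulen-5-yl]pent-2-ynoate, via lithium acetylide 17 (not isolated)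
Conditions: MeLi·LiBr, THF, 0 °C to rt; ClCO2Me, −78 °C
Reagents that add atoms: methyl chloroformate, COC(=O)Cl
Why: Methyllithium attacks silicon and frees the lithium acetylide 17 (desilylative metalation), which is acylated by methyl chloroformate without touching the silyl ether or the ring alkene.

**Step 12**
Reactants: 18 (the alkynoate)
Product: 19 methyl (2Z)-5-[(2R,4aS,5R,9aS)-2-(tert-butyldimethylsilyloxy)-1,1,4a-trimethyl-2,3,4,4a,5,8,9,9a-octahydro-1H-benzo[7]annulen-5-yl]-3-methylpent-2-enoate
Conditions: Me2CuLi (CuI, MeLi), THF, −78 °C; aq. NH4Cl at −78 °C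
Reagents that add atoms: lithium dimethylcuprate, [Li+].C[Cu-]C
Why: Syn carbocupration of the alkynoate at low temperature followed by cold protonation places the new methyl group cis to H14 and the chain cis to the ester, which is the required Z geometry.

**Step 13**
Reactants: 19 (the silylated Z-enoate)
Product: 20 methyl (2Z)-5-[(2R,4aS,5R,9aS)-2-hydroxy-1,1,4a-trimethyl-2,3,4,4a,5,8,9,9a-octahydro-1H-benzo[7]annulen-5-yl]-3-methylpent-2-enoate
Conditions: 48% aq. HF, MeCN, rt
Reagents that add atoms: none
Why: Fluoride-driven cleavage of the silyl ether frees the C3 alcohol before any epimerisable aldehyde is present.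

**Step 14**
Reactants: 20 (the hydroxy cycloheptene Z-enoate)
Product: 23 methyl (2Z)-5-[(1R,2R,4aS,6R,8aS)-2-formyl-6-hydroxy-5,5,8a-trimethyldecahydronaphthalen-1-yl]-3-methylpent-2-enoate, via epoxide 21 (not isolated), via bromohydrin magnesium salt 22 (not isolated)
Conditions: DMDO, acetone–CH2Cl2, 0 °C; evaporate; MgBr2·OEt2, Et2O–PhH, 0 to 45 °C; pH 7 buffer
Reagents that add atoms: dimethyldioxirane, CC1(C)OO1
Why: Dimethyldioxirane epoxidises the only electron-rich alkene, C17=C8, from the face opposite to C20 and the C9 chain to give 21; MgBr2 opens 21 by backside attack of bromide to the trans-bromohydrin salt 22, and on warming the ring bond C9–C17, which lies antiperiplanar to the pseudo-equatorial C8–Br bond, shifts to C8 as bromide leaves and C17 becomes the formyl carbon. The closest known reaction type is the magnesium- or lithium-halide-mediated contraction of cycloalkene oxides to the next lower cycloalkanecarbaldehydes, a semipinacol rearrangement of a halohydrin salt. Ring B is closed by this suprafacial 1,2-alkyl shift and not by an exo or endo cyclisation: the seven-membered ring C5–C6–C7–C8–C17–C9–C10 expels C17 and the new C8–C9 bond completes the six-membered ring. C8 is the only new stereocentre and is fixed by two successive inversions (bromide in, C9 in), which leave the formyl group on the face from which bromide entered, the face of C20 and of the C9 chain, so that the axial, contra-thermodynamic aldehyde results while C9 migrates with retention. The step needs face selectivity (secured by the pseudo-axial C20 methyl and the C9 chain), chemoselectivity (the enoate alkene is electron-poor) and alkyl shift instead of hydride shift (in the trans-bromohydrin only the ring bond can stand anti to C–Br, and the diaxial conformer merely returns to 21), whereas the site of bromide attack is irrelevant because opening at C17 followed by shift of C7 gives the same aldehyde with the same configuration. The flexible seven-membered ring lets the first-formed diaxial salt relax to the diequatorial conformer that rearranges, and the neutral medium should spare the free C3 hydroxyl, the ester and the epimerisable C8 centre.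

**Compound list**

1 | cycloheptane-1,3-dione | O=C1CCCCC(=O)C1 | starting material
2 | 2-methylcycloheptane-1,3-dione | CC1C(=O)CCCCC1=O | intermediate
3 | pent-1-en-3-one | C=CC(=O)CC | starting material
4 | 2-methyl-2-(3-oxopentyl)cycloheptane-1,3-dione | CCC(=O)CCC1(C)C(=O)CCCCC1=O | intermediate
5 | (4aR)-1,4a-dimethyl-4,4a,6,7,8,9-hexahydro-3H-benzo[7]annulene-2,5-dione | O=C1CCCCC2=C(C)C(=O)CC[C@@]12C | intermediate
6 | (4aR)-1,4a-dimethyl-4,4a,6,7,8,9-hexahydro-3H-spiro[benzo[7]annulene-5,2'-[1,3]dioxolan]-2-one | O1CCOC12CCCCC3=C(C)C(=O)CC[C@@]23C | intermediate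
7 | lithium C3=C4 enolate of the trans-fused (4aR,9aR) ketal ketone | O1CCOC12CCCC[C@@H]3C(C)=C(O[Li])CC[C@@]23C | intermediate
8 | (4aR,9aR)-1,1,4a-trimethylperhydrospiro[benzo[7]annulene-5,2'-[1,3]dioxolan]-2-one | O1CCOC12CCCC[C@@H]3C(C)(C)C(=O)CC[C@@]23C | intermediate
9 | (2R,4aR,9aR)-1,1,4a-trimethylperhydrospiro[benzo[7]annulene-5,2'-[1,3]dioxolan]-2-ol | O1CCOC12CCCC[C@@H]3C(C)(C)[C@H](O)CC[C@@]23C | intermediate
10 | (2R,4aR,9aR)-2-hydroxy-1,1,4a-trimethylperhydrobenzo[7]annulen-5-one | O=C1CCCC[C@@H]2C(C)(C)[C@H](O)CC[C@@]12C | intermediate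
11 | (2R,4aR,9aR)-2-(tert-butyldimethylsilyloxy)-1,1,4a-trimethylperhydrobenzo[7]annulen-5-one | O=C1CCCC[C@@H]2C(C)(C)[C@H](O[Si](C)(C)C(C)(C)C)CC[C@@]12C | intermediate
12 | (2R,4aR,9aR)-2-(tert-butyldimethylsilyloxy)-1,1,4a-trimethyl-1,2,3,4,4a,8,9,9a-octahydro-5H-benzo[7]annulen-5-one | O=C1C=CCC[C@@H]2C(C)(C)[C@H](O[Si](C)(C)C(C)(C)C)CC[C@@]12C | intermediate
13 | (4-bromobut-1-yn-1-yl)trimethylsilane | C[Si](C)(C)C#CCCBr | starting material
14 | bromomagnesium (2R,4aR,5R,9aR) tertiary allylic alkoxide | C[Si](C)(C)C#CCC[C@@]1(O[Mg]Br)C=CCC[C@@H]2C(C)(C)[C@H](O[Si](C)(C)C(C)(C)C)CC[C@@]12C | intermediate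
15 | (2R,4aR,5R,9aR) tertiary allylic methyl carbonate | C[Si](C)(C)C#CCC[C@@]1(OC(=O)OC)C=CCC[C@@H]2C(C)(C)[C@H](O[Si](C)(C)C(C)(C)C)CC[C@@]12C | intermediate
16 | (2R,4aS,5R,9aS) cycloheptene with 4-(trimethylsilyl)but-3-ynyl chain on C9 | C[Si](C)(C)C#CCC[C@@H]1C=CCC[C@@H]2C(C)(C)[C@H](O[Si](C)(C)C(C)(C)C)CC[C@@]12C | intermediate
17 | lithium acetylide of the desilylated alkyne | [Li]C#CCC[C@@H]1C=CCC[C@@H]2C(C)(C)[C@H](O[Si](C)(C)C(C)(C)C)CC[C@@]12C | intermediate
18 | (2R,4aS,5R,9aS) methyl pent-2-ynoate | COC(=O)C#CCC[C@@H]1C=CCC[C@@H]2C(C)(C)[C@H](O[Si](C)(C)C(C)(C)C)CC[C@@]12C | intermediate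
19 | (2R,4aS,5R,9aS) silylated methyl (2Z)-3-methylpent-2-enoate | COC(=O)/C=C(/C)CC[C@@H]1C=CCC[C@@H]2C(C)(C)[C@H](O[Si](C)(C)C(C)(C)C)CC[C@@]12C | intermediate
20 | methyl (2Z)-5-[(2R,4aS,5R,9aS)-2-hydroxy-1,1,4a-trimethyl-2,3,4,4a,5,8,9,9a-octahydro-1H-benzo[7]annulen-5-yl]-3-methylpent-2-enoate | COC(=O)/C=C(/C)CC[C@@H]1C=CCC[C@@H]2C(C)(C)[C@H](O)CC[C@@]12C | intermediate
21 | methyl (2Z)-5-[(2R,4aR,5S,6R,7S,9aS)-6,7-epoxy-2-hydroxy-1,1,4a-trimethylperhydrobenzo[7]annulen-5-yl]-3-methylpent-2-enoate | COC(=O)/C=C(/C)CC[C@@H]1[C@H]3O[C@H]3CC[C@@H]2C(C)(C)[C@H](O)CC[C@@]12C | intermediate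
22 | bromomagnesium 6-alkoxide of the (2R,4aR,5S,6R,7R,9aS)-7-bromo-6-hydroxy compound | COC(=O)/C=C(/C)CC[C@@H]1[C@@H](O[Mg]Br)[C@H](Br)CC[C@@H]2C(C)(C)[C@H](O)CC[C@@]12C | intermediate
23 | methyl (2Z)-5-[(1R,2R,4aS,6R,8aS)-2-formyl-6-hydroxy-5,5,8a-trimethyldecahydronaphthalen-1-yl]-3-methylpent-2-enoate | COC(=O)/C=C(/C)CC[C@@H]1[C@H](C=O)CC[C@@H]2C(C)(C)[C@H](O)CC[C@@]12C | target

Total step count: 14. Longest linear sequence: 14 steps (1 to 23).

**Steps most likely to fail**

**Step 14.** Several processes may interfere: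
- incomplete face selectivity in the epoxidation;
- return of the bromohydrin salt to the epoxide;
- bromide exchange to the cis-bromohydrin followed by hydride shift to a cycloheptanone;
- capture of the alkoxide by the enoate;
- epimerisation at C8 on prolonged warming.

The fallback sets out from 20 and comes back at 23. It separates the two inversions and replaces the thermal push of the alkoxide by a halophilic pull. Compound 20 is epoxidised with mCPBA/NaHCO3 and epoxide 21 is purified. LiI/AcOH in THF at −20 °C opens it to the trans-iodohydrin F1. Ag2CO3 on Celite in benzene at 0 °C then removes iodide and triggers the same 1,2-shift under cold neutral conditions (Tiffeneau-type semipinacol rearrangement of an iodohydrin).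

**Step 3.** The aldol step may differentiate the two ring carbonyls poorly, or dehydration may be sluggish in the seven-membered series. The fallback sets out from 4 and comes back at 5. Pyrrolidine/AcOH cyclodehydration gives the racemic enedione F2. An enzymatic kinetic resolution with an (S)-selective ketoreductase (NADPH, glucose dehydrogenase, glucose, pH 7) reduces the C9 ketone of the unwanted enantiomer to the hydroxy enone F3. This is removed by chromatography and leaves 5.

**Step 10.** Three failures are possible: hydride delivery to the wrong allyl terminus, loss of a proton from the allyl complex to a diene, or a wrong carbinol configuration carried over from step 9 that would place hydride on the wrong face. The fallback sets out from 12 and comes back at 16, and it does not depend on the carbinol configuration.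
- The Grignard adduct is quenched with water to give the tertiary allylic alcohol F4.
- Pyridinium chlorochromate (C5H5NH[CrO3Cl]) effects the Dauben–Michno oxidative transposition to the transposed enone F5.
- Luche reduction (NaBH4, CeCl3·7H2O, MeOH) from the open face gives the allylic alcohol F6.
- Mitsunobu displacement with 2-nitrobenzenesulfonylhydrazide (PPh3, DEAD, −30 °C) inverts C8 to the sulfonylhydrazine F7.
- On warming, F7 gives the allylic diazene F8, which hands its hydrogen to C9 on the face opposite to C20 as nitrogen leaves (Myers reductive transposition) and gives 16.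

**Further compounds**

F1 | step 14 | methyl (2Z)-5-[(2R,4aR,5S,6R,7R,9aS)-2,6-dihydroxy-7-iodo-1,1,4a-trimethylperhydrobenzo[7]annulen-5-yl]-3-methylpent-2-enoate | COC(=O)/C=C(/C)CC[C@@H]1[C@@H](O)[C@H](I)CC[C@@H]2C(C)(C)[C@H](O)CC[C@@]12C
F2 | step 3 | racemic 1,4a-dimethyl-4,4a,6,7,8,9-hexahydro-3H-benzo[7]annulene-2,5-dione | O=C1CCCCC2=C(C)C(=O)CCC12C
F3 | step 3 | (4aS,5S)-5-hydroxy-1,4a-dimethyl-3,4,4a,5,6,7,8,9-octahydro-2H-benzo[7]annulen-2-one | O[C@H]1CCCCC2=C(C)C(=O)CC[C@]12C
F4 | step 10 | (2R,4aR,5R,9aR) tertiary allylic alcohol corresponding to 14 | C[Si](C)(C)C#CCC[C@@]1(O)C=CCC[C@@H]2C(C)(C)[C@H](O[Si](C)(C)C(C)(C)C)CC[C@@]12C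
F5 | step 10 | transposed enone (C9=C17, C8 ketone) | C[Si](C)(C)C#CCCC1=CC(=O)CC[C@@H]2C(C)(C)[C@H](O[Si](C)(C)C(C)(C)C)CC[C@@]12C
F6 | step 10 | (7R) allylic alcohol (C8 hydroxyl on the face of C20) | C[Si](C)(C)C#CCCC1=C[C@H](O)CC[C@@H]2C(C)(C)[C@H](O[Si](C)(C)C(C)(C)C)CC[C@@]12C
F7 | step 10 | (7S) N-allyl-N-(2-nitrobenzenesulfonyl)hydrazine | C[Si](C)(C)C#CCCC1=C[C@@H](N(N)S(=O)(=O)c3ccccc3[N+](=O)[O-])CC[C@@H]2C(C)(C)[C@H](O[Si](C)(C)C(C)(C)C)CC[C@@]12C
F8 | step 10 | (7S) allylic diazene | C[Si](C)(C)C#CCCC1=C[C@@H](N=N)CC[C@@H]2C(C)(C)[C@H](O[Si](C)(C)C(C)(C)C)CC[C@@]12C
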